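The 20-membered lactone ring (C1 carbonyl to C19–O) is closed at C14–C15, the middle of the unfunctionalised C7–C18 polymethylene arc, remote from the C5–C6 epoxide ring, the C2–C3 enoate and all six stereocentres. Ring-closing olefin metathesis of an acyclic diene ester forms this bond and the macrocycle in one operation. In the precursor the C2≡C3 triple bond is held as its Co2(CO)6 complex: the cluster bends the C1–C4 rod, blocks enyne metathesis and shields the alkyne while C14=C15 is saturated by diimide. Decomplexation, cis-semihydrogenation and desilylation follow. The diene ester comes from an epoxy-ynoic acid (C1–C14) and an all-syn triol fragment (C15–C24).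

Key step: step 13

Remarks. Atom numbers follow the target: C1 lactone carbonyl, C2=C3, C4 carbinol, C5–C6 epoxide, C7–C18 (CH2)12, C19 lactone carbinol, C21 and C23 side-chain carbinols, C24 methyl. TBS = tert-butyldimethylsilyl. CIP descriptors change with protection and complexation although the spatial arrangement is unchanged.
Assumption: the sense of induction is taken as (R,R)-ProPhenol giving the (4S)-carbinol in step 2 and the (R,R)-TADDOL titanate giving Si-face attack in step 10; the antipodal ligand would be used if either proved reversed.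

Step 1
Reactants: 1 dec-9-enal; 2 (triphenylphosphoranylidene)acetaldehyde
Product: 3 (2E)-dodeca-2,11-dienal
Conditions: toluene, 80 °C
Reagents that add atoms: none
Why: Wittig olefination with the stabilised formylmethylene ylide should give the (E)-enal selectively and adds the C4–C5 carbons to C6.

Step 2
Reactants: 3 (2E)-dodeca-2,11-dienal; 4 methyl prop-2-ynoate
Product: 5 methyl (4S,5E)-4-hydroxypentadeca-5,14-dien-2-ynoate
Conditions: Me2Zn (3 equiv), (R,R)-ProPhenol (10 mol%), Ph3P=O (20 mol%), toluene, 4 °C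
Reagents that add atoms: none
Why: Zinc–ProPhenol-catalysed asymmetric alkynylation: the dinuclear zinc alkynylide formed from 4 and Me2Zn adds 1,2 to the enal inside the chiral ligand pocket, so C4 is set by catalyst control.

Step 3
Reactants: 5 methyl (4S,5E)-4-hydroxypentadeca-5,14-dien-2-ynoate
Product: 6 methyl (4S,5E)-4-[(tert-butyldimethylsilyl)oxy]pentadeca-5,14-dien-2-ynoate
Conditions: TBSCl, imidazole, DMF, 0 °C → rt
Reagents that add atoms: tert-butyldimethylsilyl chloride C[Si](C)(Cl)C(C)(C)C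
Why: Standard silylation of a secondary propargylic alcohol; the silyl ether blocks the C4 hydroxyl during epoxidation and later prevents butenolide formation.

Step 4
Reactants: 6 methyl (4S,5E)-4-[(tert-butyldimethylsilyl)oxy]pentadeca-5,14-dien-2-ynoate
Product: 7 methyl (4R)-4-[(tert-butyldimethylsilyl)oxy]-4-[(2R,3S)-3-(non-8-en-1-yl)oxiran-2-yl]but-2-ynoate
Conditions: 1,2:4,5-di-O-isopropylidene-β-L-erythro-2,3-hexodiulo-2,6-pyranose (enantiomer of the Shi ketone, 30 mol%), Oxone (2KHSO5·KHSO4·K2SO4), K2CO3, Bu4NHSO4, MeCN/CH2(OMe)2/aq. Na2B4O7 buffer, 0 °C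
Reagents that add atoms: potassium peroxymonosulfate [K+].[O-]S(=O)(=O)OO
Why: Shi epoxidation: the chiral dioxirane transfers oxygen to the electron-richer trans-disubstituted C5=C6 bond through a spiro transition state, the L-configured ketone selecting the face that gives the trans-epoxide threo to C4 by reagent control, while the terminal alkene and the electron-poor alkyne should react far more slowly.

Step 5
Reactants: 7 methyl (4R)-4-[(tert-butyldimethylsilyl)oxy]-4-[(2R,3S)-3-(non-8-en-1-yl)oxiran-2-yl]but-2-ynoate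
Product: 8 (4R)-4-[(tert-butyldimethylsilyl)oxy]-4-[(2R,3S)-3-(non-8-en-1-yl)oxiran-2-yl]but-2-ynoic acid
Conditions: LiOH, THF/H2O, 0 °C; then 1 M HCl to pH 4 at 0 °C
Reagents that add atoms: lithium hydroxide [Li+].[OH-]
Why: Saponification (acyl substitution by hydroxide) of the methyl ynoate at 0 °C should leave the epoxide and the silyl ether intact.

Step 6
Reactants: 9 ethyl (3R)-3-hydroxybutanoate; 10 N-methoxy-N-methylacetamide
Product: 11 (5R)-5-hydroxy-N-methoxy-N-methyl-3-oxohexanamide
Conditions: LiN(iPr)2 (3.3 equiv), 10 (3.3 equiv), THF, −78 °C; then 9, −78 → −20 °C; AcOH quench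
Reagents that add atoms: none
Why: Crossed Claisen condensation: the lithium enolate of the Weinreb acetamide acylates the ester, excess base covering the free hydroxyl and the acidic β-keto amide, and C23 is carried over unchanged from the chiral pool.

Step 7
Reactants: 11 (5R)-5-hydroxy-N-methoxy-N-methyl-3-oxohexanamide
Product: 12 (3R,5R)-3,5-dihydroxy-N-methoxy-N-methylhexanamide
Conditions: Et2BOMe, NaBH4, THF/MeOH 4:1, −78 °C; AcOH; MeOH azeotrope
Reagents that add atoms: none
Why: Narasaka–Prasad reduction: Et2BOMe ties the β-hydroxy ketone into a six-membered boron chelate and external hydride attacks axially, which should set C21 syn to C23.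

Step 8
Reactants: 12 (3R,5R)-3,5-dihydroxy-N-methoxy-N-methylhexanamide
Product: 13 (3R,5R)-3,5-bis[(tert-butyldimethylsilyl)oxy]-N-methoxy-N-methylhexanamide
Conditions: TBSOTf (2.5 equiv), 2,6-lutidine, CH2Cl2, −78 → 0 °C
Reagents that add atoms: tert-butyldimethylsilyl trifluoromethanesulfonate C[Si](C)(OS(=O)(=O)C(F)(F)F)C(C)(C)C
Why: The silyl triflate with a hindered pyridine base silylates both secondary hydroxyls without touching the Weinreb amide.

Step 9
Reactants: 13 (3R,5R)-3,5-bis[(tert-butyldimethylsilyl)oxy]-N-methoxy-N-methylhexanamide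
Product: 14 (3R,5R)-3,5-bis[(tert-butyldimethylsilyl)oxy]hexanal
Conditions: iBu2AlH (1.2 equiv), THF, −78 °C; aq. KNaC4H4O6 (Rochelle salt)
Reagents that add atoms: none
Why: Weinreb amide reduction stops at the aldehyde because the chelated tetrahedral aluminium adduct collapses only on work-up.

Step 10
Reactants: 14 (3R,5R)-3,5-bis[(tert-butyldimethylsilyl)oxy]hexanal; 15 5-bromopent-1-ene
Product: 18 (6S,8S,10R)-8,10-bis[(tert-butyldimethylsilyl)oxy]undec-1-en-6-ol, via pent-4-en-1-ylmagnesium bromide 16 (not isolated), via bis(pent-4-en-1-yl)zinc 17 (not isolated)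
Conditions: 15, Mg, Et2O; ZnCl2 (0.5 equiv), then 1,4-dioxane, filtration; Ti(OiPr)4 (1.2 equiv), (R,R)-TADDOL·Ti(OiPr)2 (20 mol%), toluene, −25 °C, then 14
Reagents that add atoms: none
Why: Titanium TADDOLate-catalysed enantioselective dialkylzinc addition: the (R,R)-titanate should steer the pentenyl group of 17 to the Si face of the aldehyde, setting C19 (S, syn to C21) by catalyst control.

Step 11
Reactants: 8 (4R)-4-[(tert-butyldimethylsilyl)oxy]-4-[(2R,3S)-3-(non-8-en-1-yl)oxiran-2-yl]but-2-ynoic acid; 18 (6S,8S,10R)-8,10-bis[(tert-butyldimethylsilyl)oxy]undec-1-en-6-ol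
Product: 19 (6S,8S,10R)-8,10-bis[(tert-butyldimethylsilyl)oxy]undec-1-en-6-yl (4R)-4-[(tert-butyldimethylsilyl)oxy]-4-[(2R,3S)-3-(non-8-en-1-yl)oxiran-2-yl]but-2-ynoate
Conditions: DCC (1.3 equiv), DMAP (10 mol%), CH2Cl2, −20 → 0 °C
Reagents that add atoms: none
Why: Steglich esterification via the O-acylisourea and acylpyridinium ion acylates the C19 hydroxyl with retention; low temperature and catalytic DMAP limit conjugate addition to the ynoate.

Step 12
Reactants: 19 (6S,8S,10R)-8,10-bis[(tert-butyldimethylsilyl)oxy]undec-1-en-6-yl (4R)-4-[(tert-butyldimethylsilyl)oxy]-4-[(2R,3S)-3-(non-8-en-1-yl)oxiran-2-yl]but-2-ynoate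
Product: 20 hexacarbonyldicobalt complex of 19 (Co2(CO)6 unit bridging the C2≡C3 triple bond; organic part and descriptors as in 19)
Conditions: Co2(CO)8 (1.1 equiv), CH2Cl2, rt
Reagents that add atoms: dicobalt octacarbonyl O=C=[Co](=C=O)(=C=O)(=C=O)[Co](=C=O)(=C=O)(=C=O)=C=O
Why: The alkyne displaces two CO ligands of Co2(CO)8 to give the stable μ-alkyne Co2(CO)6 complex (alkyne protection of the Nicholas type), while alkenes, epoxide and silyl ethers do not react.

Step 13
Reactants: 20 hexacarbonyldicobalt complex of 19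
Product: 21 Co2(CO)6 complex (bridging C2≡C3) of (4R,5R,6S,19S,21S,23R)-4,21,23-tris[(tert-butyldimethylsilyl)oxy]-5,6-epoxytetracos-14-en-2-yn-19-olide (14E/14Z mixture; descriptors given for the metal-free alkyne)
Conditions: second-generation Grubbs catalyst RuCl2(=CHPh)(PCy3)(H2IMes) (10 mol%), CH2Cl2 (1 mM), 40 °C
Reagents that add atoms: none
Why: The ruthenium benzylidene exchanges with one terminal alkene by [2+2] cycloaddition and cycloreversion, and the resulting chain-bound alkylidene engages the second terminal alkene through a ruthenacyclobutane that releases ethene and forms C14=C15 (Chauvin mechanism). The closest known reaction type is macrocyclic ring-closing olefin metathesis of diene esters to macrolactones, which is also known to proceed on Co2(CO)6-complexed alkynes. The 20-membered ring closes by head-to-tail union of the two chain termini at high dilution, driven by loss of ethene; the epoxide ring is not involved. No stereocentre is formed, and the E/Z ratio at C14=C15 is irrelevant because this bond is saturated in step 14. The step needs selectivity for the two monosubstituted alkenes over the alkyne and over intermolecular metathesis: the cobalt cluster removes the alkyne from play and bends C1–C4 to bring the termini together, the reacting carbons lie far from all six stereocentres, and 1 mM dilution should suppress oligomers.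

Step 14
Reactants: 21 Co2(CO)6 complex of the 14-ene macrolactone
Product: 22 Co2(CO)6 complex (bridging C2≡C3) of 23
Conditions: 2-nitrobenzenesulfonylhydrazide (excess, in portions), Et3N, CH2Cl2, rt
Reagents that add atoms: none
Why: Diimide, released from the sulfonylhydrazide, delivers H2 to the unhindered C14=C15 bond through a concerted cyclic transition state, whereas the cobalt-bound alkyne, the epoxide and the silyl ethers are not substrates.

Step 15
Reactants: 22 Co2(CO)6 complex of 23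
Product: 23 (4R,5R,6S,19S,21S,23R)-4,21,23-tris[(tert-butyldimethylsilyl)oxy]-5,6-epoxytetracos-2-yn-19-olide
Conditions: (NH4)2Ce(NO3)6 (5 equiv), acetone, −78 → −30 °C
Reagents that add atoms: none
Why: Oxidative decomplexation: tetravalent cerium oxidises the cobalt cluster and releases the alkyne, and short exposure at low temperature should spare the epoxide and the silyl ethers.

Step 16
Reactants: 23 (4R,5R,6S,19S,21S,23R)-4,21,23-tris[(tert-butyldimethylsilyl)oxy]-5,6-epoxytetracos-2-yn-19-olide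
Product: 24 (2Z,4R,5R,6S,19S,21S,23R)-4,21,23-tris[(tert-butyldimethylsilyl)oxy]-5,6-epoxytetracos-2-en-19-olide
Conditions: H2 (1 atm), Pd/CaCO3 poisoned with Pb(OAc)2 (Lindlar catalyst), quinoline, EtOAc, rt
Reagents that add atoms: none
Why: Lindlar semihydrogenation delivers H2 syn to the alkyne on poisoned palladium and should stop at the (2Z)-enoate, the C4 silyl ether preventing cyclisation to a butenolide.

Step 17
Reactants: 24 (2Z,4R,5R,6S,19S,21S,23R)-4,21,23-tris[(tert-butyldimethylsilyl)oxy]-5,6-epoxytetracos-2-en-19-olide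
Product: 25 (2Z,4R,5S,6S,19S,21R,23R)-5,6-epoxy-4,21,23-trihydroxytetracos-2-en-19-olide (CNP0461152.1)
Conditions: HF·pyridine, pyridine, THF, 0 °C → rt
Reagents that add atoms: none
Why: Pyridine-buffered HF cleaves the three silyl ethers by Si–F bond formation without base, which should avoid acyl migration or translactonisation and spare the trans-epoxide.

Compound list
1 | dec-9-enal | C=CCCCCCCCC=O | starting material
2 | (triphenylphosphoranylidene)acetaldehyde | O=CC=P(c1ccccc1)(c1ccccc1)c1ccccc1 | starting material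
3 | (2E)-dodeca-2,11-dienal | C=CCCCCCCC/C=C/C=O | intermediate
4 | methyl prop-2-ynoate | C#CC(=O)OC | starting material
5 | methyl (4S,5E)-4-hydroxypentadeca-5,14-dien-2-ynoate | C=CCCCCCCC/C=C/[C@H](O)C#CC(=O)OC | intermediate
6 | methyl (4S,5E)-4-[(tert-butyldimethylsilyl)oxy]pentadeca-5,14-dien-2-ynoate | C=CCCCCCCC/C=C/[C@H](O[Si](C)(C)C(C)(C)C)C#CC(=O)OC | intermediate
7 | methyl (4R)-4-[(tert-butyldimethylsilyl)oxy]-4-[(2R,3S)-3-(non-8-en-1-yl)oxiran-2-yl]but-2-ynoate | C=CCCCCCCC[C@@H]1O[C@H]1[C@H](O[Si](C)(C)C(C)(C)C)C#CC(=O)OC | intermediate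
8 | (4R)-4-[(tert-butyldimethylsilyl)oxy]-4-[(2R,3S)-3-(non-8-en-1-yl)oxiran-2-yl]but-2-ynoic acid | C=CCCCCCCC[C@@H]1O[C@H]1[C@H](O[Si](C)(C)C(C)(C)C)C#CC(=O)O | intermediate
9 | ethyl (3R)-3-hydroxybutanoate | C[C@@H](O)CC(=O)OCC | starting material
10 | N-methoxy-N-methylacetamide | CC(=O)N(C)OC | starting material
11 | (5R)-5-hydroxy-N-methoxy-N-methyl-3-oxohexanamide | C[C@@H](O)CC(=O)CC(=O)N(C)OC | intermediate
12 | (3R,5R)-3,5-dihydroxy-N-methoxy-N-methylhexanamide | C[C@@H](O)C[C@@H](O)CC(=O)N(C)OC | intermediate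
13 | (3R,5R)-3,5-bis[(tert-butyldimethylsilyl)oxy]-N-methoxy-N-methylhexanamide | C[C@@H](O[Si](C)(C)C(C)(C)C)C[C@@H](O[Si](C)(C)C(C)(C)C)CC(=O)N(C)OC | intermediate
14 | (3R,5R)-3,5-bis[(tert-butyldimethylsilyl)oxy]hexanal | C[C@@H](O[Si](C)(C)C(C)(C)C)C[C@@H](O[Si](C)(C)C(C)(C)C)CC=O | intermediate
15 | 5-bromopent-1-ene | C=CCCCBr | starting material
16 | pent-4-en-1-ylmagnesium bromide | C=CCCC[Mg]Br | intermediate (not isolated)
17 | bis(pent-4-en-1-yl)zinc | C=CCCC[Zn]CCCC=C | intermediate (not isolated)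
18 | (6S,8S,10R)-8,10-bis[(tert-butyldimethylsilyl)oxy]undec-1-en-6-ol | C[C@@H](O[Si](C)(C)C(C)(C)C)C[C@@H](O[Si](C)(C)C(C)(C)C)C[C@@H](O)CCCC=C | intermediate
19 | (6S,8S,10R)-8,10-bis[(tert-butyldimethylsilyl)oxy]undec-1-en-6-yl (4R)-4-[(tert-butyldimethylsilyl)oxy]-4-[(2R,3S)-3-(non-8-en-1-yl)oxiran-2-yl]but-2-ynoate | C[C@@H](O[Si](C)(C)C(C)(C)C)C[C@@H](O[Si](C)(C)C(C)(C)C)C[C@@H](OC(=O)C#C[C@@H](O[Si](C)(C)C(C)(C)C)[C@@H]1O[C@H]1CCCCCCCC=C)CCCC=C | intermediate
20 | hexacarbonyldicobalt complex of 19 (Co2(CO)6 bridging C2≡C3) | C[C@@H](O[Si](C)(C)C(C)(C)C)C[C@@H](O[Si](C)(C)C(C)(C)C)C[C@@H](OC(=O)C12[Co]3(=C=O)(=C=O)(=C=O)[Co]1(=C=O)(=C=O)(=C=O)C23[C@@H](O[Si](C)(C)C(C)(C)C)[C@@H]4O[C@H]4CCCCCCCC=C)CCCC=C | intermediate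
21 | Co2(CO)6 complex (bridging C2≡C3) of (4R,5R,6S,19S,21S,23R)-4,21,23-tris[(tert-butyldimethylsilyl)oxy]-5,6-epoxytetracos-14-en-2-yn-19-olide (14E/14Z mixture) | C[C@@H](O[Si](C)(C)C(C)(C)C)C[C@@H](O[Si](C)(C)C(C)(C)C)C[C@@H]1CCCC=CCCCCCCC[C@@H]2O[C@H]2[C@H](O[Si](C)(C)C(C)(C)C)C34[Co]5(=C=O)(=C=O)(=C=O)[Co]3(=C=O)(=C=O)(=C=O)C45C(=O)O1 | intermediate
22 | Co2(CO)6 complex (bridging C2≡C3) of 23 | C[C@@H](O[Si](C)(C)C(C)(C)C)C[C@@H](O[Si](C)(C)C(C)(C)C)C[C@@H]1CCCCCCCCCCCC[C@@H]2O[C@H]2[C@H](O[Si](C)(C)C(C)(C)C)C34[Co]5(=C=O)(=C=O)(=C=O)[Co]3(=C=O)(=C=O)(=C=O)C45C(=O)O1 | intermediate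
23 | (4R,5R,6S,19S,21S,23R)-4,21,23-tris[(tert-butyldimethylsilyl)oxy]-5,6-epoxytetracos-2-yn-19-olide | C[C@@H](O[Si](C)(C)C(C)(C)C)C[C@@H](O[Si](C)(C)C(C)(C)C)C[C@@H]1CCCCCCCCCCCC[C@@H]2O[C@H]2[C@H](O[Si](C)(C)C(C)(C)C)C#CC(=O)O1 | intermediate
24 | (2Z,4R,5R,6S,19S,21S,23R)-4,21,23-tris[(tert-butyldimethylsilyl)oxy]-5,6-epoxytetracos-2-en-19-olide | C[C@@H](O[Si](C)(C)C(C)(C)C)C[C@@H](O[Si](C)(C)C(C)(C)C)C[C@@H]1CCCCCCCCCCCC[C@@H]2O[C@H]2[C@H](O[Si](C)(C)C(C)(C)C)/C=C\C(=O)O1 | intermediate
25 | (2Z,4R,5S,6S,19S,21R,23R)-5,6-epoxy-4,21,23-trihydroxytetracos-2-en-19-olide (CNP0461152.1) | C[C@@H](O)C[C@@H](O)C[C@@H]1CCCCCCCCCCCC[C@@H]2O[C@H]2[C@H](O)/C=C\C(=O)O1 | target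

Total step count: 17.
Longest linear sequence: 12 steps (steps 1–5 then 11–17 from 1; equally steps 6–10 then 11–17 from 9).

Steps most likely to fail

Step 14. The cobalt cluster may be lost under the amine-buffered diimide conditions, which would expose the ynoate to reduction, or the largely trans macrocyclic alkene may be reduced too slowly. The fallback does without cobalt, sets out from 19 and comes back at 24. Semihydrogenation of 19 (H2, Pd/CaCO3 poisoned with Pb(OAc)2, quinoline, EtOAc) should give (6S,8S,10R)-8,10-bis[(tert-butyldimethylsilyl)oxy]undec-1-en-6-yl (2Z,4R)-4-[(tert-butyldimethylsilyl)oxy]-4-[(2R,3S)-3-(non-8-en-1-yl)oxiran-2-yl]but-2-enoate F1. Ring-closing metathesis of F1 with the same ruthenium catalyst at 1 mM, in which the hindered cis-enoate should be a poor metathesis partner, should give (2Z,4R,5R,6S,19S,21S,23R)-4,21,23-tris[(tert-butyldimethylsilyl)oxy]-5,6-epoxytetracosa-2,14-dien-19-olide F2. Hydrogenation of F2 with H2 and RhCl(PPh3)3, a catalyst governed by steric access, should saturate the unhindered C14=C15 bond in preference to the enoate flanked by the C4 silyloxy group and give 24.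

Step 4. Facial discrimination by the dioxirane may be eroded by the adjacent C4 silyloxy centre, and the terminal alkene or the ynoate may be attacked under the basic oxidising conditions. The fallback uses hydroxyl-directed epoxidation followed by inversion, sets out from 3 and comes back at 7. Zinc–ProPhenol alkynylation of 3 with 4 using the (S,S)-ligand should give methyl (4R,5E)-4-hydroxypentadeca-5,14-dien-2-ynoate F3. Sharpless epoxidation (Ti(OiPr)4, L-(+)-diisopropyl tartrate, tBuOOH, 4 Å sieves, CH2Cl2, −20 °C), matched for this enantiomer and blind to the terminal alkene, should give the erythro epoxy alcohol methyl (4S)-4-hydroxy-4-[(2S,3S)-3-(non-8-en-1-yl)oxiran-2-yl]but-2-ynoate F4. Mitsunobu inversion at C4 (4-nitrobenzoic acid, PPh3, diisopropyl azodicarboxylate) should give methyl (4R)-4-[(4-nitrobenzoyl)oxy]-4-[(2R,3S)-3-(non-8-en-1-yl)oxiran-2-yl]but-2-ynoate F5. Mild methanolysis (K2CO3 cat., MeOH, 0 °C) should give the threo epoxy alcohol methyl (4R)-4-hydroxy-4-[(2S,3S)-3-(non-8-en-1-yl)oxiran-2-yl]but-2-ynoate F6, and silylation (TBSCl, imidazole, DMF) then gives 7.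

Step 10. Catalyst control by the titanium TADDOLate may be eroded by 1,3-induction from the β-silyloxy group, so that both C19 epimers form. The fallback makes both epimers useful, sets out from 14 and comes back at 19. Uncatalysed addition of 16 to 14 (THF, −78 °C) should give 18 together with its C6 epimer (6R,8S,10R)-8,10-bis[(tert-butyldimethylsilyl)oxy]undec-1-en-6-ol F7. After chromatographic separation 18 is esterified as in step 11, and F7 is esterified with acid 8 under Mitsunobu conditions (PPh3, diisopropyl azodicarboxylate, toluene, 0 °C) with inversion at C19, so that both epimers converge on 19.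

Further compounds
F1 | step 14 | (6S,8S,10R)-8,10-bis[(tert-butyldimethylsilyl)oxy]undec-1-en-6-yl (2Z,4R)-4-[(tert-butyldimethylsilyl)oxy]-4-[(2R,3S)-3-(non-8-en-1-yl)oxiran-2-yl]but-2-enoate | C[C@@H](O[Si](C)(C)C(C)(C)C)C[C@@H](O[Si](C)(C)C(C)(C)C)C[C@@H](OC(=O)/C=C\[C@@H](O[Si](C)(C)C(C)(C)C)[C@@H]1O[C@H]1CCCCCCCC=C)CCCC=C
F2 | step 14 | (2Z,4R,5R,6S,19S,21S,23R)-4,21,23-tris[(tert-butyldimethylsilyl)oxy]-5,6-epoxytetracosa-2,14-dien-19-olide (14E/14Z mixture) | C[C@@H](O[Si](C)(C)C(C)(C)C)C[C@@H](O[Si](C)(C)C(C)(C)C)C[C@@H]1CCCC=CCCCCCCC[C@@H]2O[C@H]2[C@H](O[Si](C)(C)C(C)(C)C)/C=C\C(=O)O1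
F3 | step 4 | methyl (4R,5E)-4-hydroxypentadeca-5,14-dien-2-ynoate | C=CCCCCCCC/C=C/[C@@H](O)C#CC(=O)OC
F4 | step 4 | methyl (4S)-4-hydroxy-4-[(2S,3S)-3-(non-8-en-1-yl)oxiran-2-yl]but-2-ynoate | C=CCCCCCCC[C@@H]1O[C@H]1[C@@H](O)C#CC(=O)OC
F5 | step 4 | methyl (4R)-4-[(4-nitrobenzoyl)oxy]-4-[(2R,3S)-3-(non-8-en-1-yl)oxiran-2-yl]but-2-ynoate | C=CCCCCCCC[C@@H]1O[C@H]1[C@H](OC(=O)c2ccc(cc2)[N+](=O)[O-])C#CC(=O)OC
F6 | step 4 | methyl (4R)-4-hydroxy-4-[(2S,3S)-3-(non-8-en-1-yl)oxiran-2-yl]but-2-ynoate | C=CCCCCCCC[C@@H]1O[C@H]1[C@H](O)C#CC(=O)OC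
F7 | step 10 | (6R,8S,10R)-8,10-bis[(tert-butyldimethylsilyl)oxy]undec-1-en-6-ol | C[C@@H](O[Si](C)(C)C(C)(C)C)C[C@@H](O[Si](C)(C)C(C)(C)C)C[C@H](O)CCCC=C
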